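At 10.0 s and again at 25.0 s of the dusk run, the left-handed substrate stands at 30.1% and 18.9% of the charge, the right-handed substrate at 47.9% and 45.1%. In the proposed steps both couplings take the same coupling partner and free catalyst, so dividing the logarithmic fall of one hand by that of the other removes time, partner and catalyst. This is the bench rule for a kinetic resolution: the right-handed fall over the left-handed fall between these two readings, the fall ratio, is 0.129, and its inverse, 7.75, is what the rule reads as a selectivity factor.

The rule lets the left-handed fraction sink without a floor, but these two readings do not tell coupling of the right-handed substrate from its racemization. If racemization carries that fall, the fall ratio, taken at the mean left-to-right ratio of the two readings, 0.524, converts into the refill ratio 0.218, the rate of racemization over that of left-handed coupling per unit of substrate, a reading that carries their scatter. The left-to-right ratio then stops sinking at a floor equal to the refill ratio over one plus itself, 0.179. That is the border, and at 25.0 s the dusk run, at 0.419, still lies above it. The flask charges partner at 1.50 times the substrates against 2.96 in the dusk run, so its coupling can slacken as partner is used, and the refill ratio, with racemization held as it was, is then divided by the fraction of partner left.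

- dusk: left-handed substrate 0.41 M; right-handed substrate 0.41 M; coupling partner 2.43 M; free catalyst 49 mM; racemization catalyst 16 mM; run made earlier
- flask: left-handed substrate 0.81 M; coupling partner 2.43 M; free catalyst 49 mM; racemization catalyst 16 mM; right-handed substrate 0.81 M; time 4.0 min

- dusk (time / s: left-handed substrate / %, right-handed substrate / %): 10.0: 30.1, 47.9; 12.0: 28.3, 47.5; 15.0: 26.1, 47.6; 25.0: 18.9, 45.1

(standard deviation of a reading: 0.5 percentage points)

- free catalyst is single-handed; left-handed substrate and right-handed substrate are mirror images of each other, charged as a racemate, each of them at the stated concentration
- steps that have been proposed: coupling partner + free catalyst + left-handed substrate -> free catalyst + left-handed product; racemization catalyst -> spent catalyst; 2 free catalyst <-> resting dimer; coupling partner <-> dormant form; coupling partner + free catalyst + right-handed substrate -> free catalyst + right-handed product; left-handed substrate + racemization catalyst <-> right-handed substrate + racemization catalyst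
- an excess is the difference of the two amounts in percent of their sum
- an excess is below zero if the other one leads

* part of the left-handed substrate and right-handed substrate charged together that has reacted at 4.0 min
* excess of left-handed product over right-handed product in the product at 4.0 min
* excess of right-handed substrate over left-handed substrate among what is left of the two at 4.0 min

The forecast gives 78% reacted, 68% for the product excess and 68% for the substrate excess, reasoning that “Left-handed substrate drains within about a minute, then sits near 15% of the right-handed”. The reckoning made here takes its conversion, which leaves 48.0% of the partner if coupling alone consumes it. The refill ratio then stands at 0.454, the floor at 0.312 and the substrate excess at 52.4%, lower than the forecast's figure.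

The flask gives 78.4% reacted, 92.9% for the product excess and 52.8% for the substrate excess.

    coupling partner + free catalyst + left-handed substrate → free catalyst + left-handed product (k = 0.920 L² mol⁻² s⁻¹)
    racemization catalyst → spent catalyst (k = 0.00350 s⁻¹)
    2 free catalyst ⇌ resting dimer, settled at all times (K = 20.0 L mol⁻¹)
    coupling partner ⇌ dormant form (K = 0.720, k = 0.00840 s⁻¹)
    coupling partner + free catalyst + right-handed substrate → free catalyst + right-handed product (k = 0.0150 L² mol⁻² s⁻¹)
    left-handed substrate + racemization catalyst ⇌ right-handed substrate + racemization catalyst, rate k6*[racemization catalyst]*[left-handed substrate] forward; the back reaction follows from the equilibrium constant (k = 0.640 L mol⁻¹ s⁻¹)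

At 4.00 min racemization takes left-handed substrate in the flask at 0.00442 s⁻¹ per unit against 0.0146 s⁻¹ for coupling, the left-to-right ratio stands at 0.308, and the refill ratio scaled by the racemization catalyst and partner left gives a floor of 0.262. In the neighbouring flask with 0.20 M of free catalyst, the same scaling, with free catalyst added, gives a floor of 0.144, while that flask stands at 0.153, with a substrate excess of 73.5%.

(All runs come from a simulation with constants of no real substance; scatter was added.)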